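# Proposal: CNP0228781.2 from (S)-carvone by a carvone-based three-component assembly around C5 and C10

Atom numbering used throughout: ring C5–C10; C14 methyl and the C1–C2 oxirane on C10; arm C4(=C15)–C3 on C5; methacrylate on O6; arm C11(=C13)–C12 on C7, closed as lactone to O8; free hydroxyl on C9. "Lower face" is the ring face that carries C14, "upper face" the opposite one.

## Analysis of the target

CNP0228781.2 is an elemane-type lactone: one cyclohexane ring (C5–C10) in which every carbon is substituted, trans-fused across C7–C8 to an α-methylene-γ-butyrolactone (C11, C12, C13, O8). C5 carries a 2-formylvinyl arm, O6 a methacrylate, C9 a free hydroxyl, and the quaternary C10 a methyl group and a monosubstituted oxirane. The six ring carbons are contiguous stereocentres and C1 is a seventh. C4, O6, C11 and C14 lie on the lower face; C1, O8 and O9 on the upper face. In the chair both arms, O8 and C1 are equatorial, O6 and O9 are axial, and O6 is 1,3-diaxial to C14; C1 is R. The three Michael acceptors (enal, methylene lactone, methacrylate) exclude nucleophiles, hydrides and strong base late in the route, and the oxirane can be opened under acid by the nearby O9 hydroxyl. The hard points are the quaternary C10 between C5 and C9, the all-cis C5/C6/C7 triad, the distinction of three secondary oxygens, and the configuration of C1, which lies outside the ring. The strategy rests on the fact that C7 with its three-carbon branch, C8, the C9 oxygen and the methyl-bearing C10 are the skeleton of (S)-carvone (1). C5 is then the enone β-carbon and C6 the γ-carbon, so a hydroxyl on C6 can steer a carbon nucleophile onto C5, and the enolate left behind can take up C1 at C10; both arms are isopropenyl groups, so one oxidation method serves the enal and the lactone.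

## Retrosynthetic reasoning

**Lactone and enal (28 to 25).** The O8–C12 bond and the two carbonyl groups are taken back to the bis(allylic alcohol) 25. An allylic-selective oxidant can raise C3 and C12 together. The C12 aldehyde can be captured only by O8, because O6 is acylated and the axial O9 cannot reach it. The last step then needs neither base nor a deprotection, which the three acceptors would not tolerate.

**Allylic oxygens (25 to 24).** Removing C3–O and C12–O returns both arms to isopropenyl groups. The forward reaction is one selenium-mediated ene and 2,3-shift sequence that must oxidise two allylic methyl groups and leave the electron-poor methacrylate alone.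

**Ester at O6 (24 to 23, 22, 21).** The acyl–O6 bond is cut before the arms are oxidised. O6 is the most hindered hydroxyl of the molecule and needs forcing acylation, which is safe only while no enal or lactone is present. O8 and O9 are masked meanwhile as the cyclic carbonate 22, which the axial O6 cannot join and which is removed by mild transesterification (23 to 24).

**Oxirane (21, 20, 19, 18, 17 to 16).** A vinyl group at C10, epoxidised under the direction of the O9 hydroxyl, was examined on the chair and set aside. O9 is gauche to C1, and oxygen delivered from it reaches the alkene while C2 points into the open sector between C9 and C14, because the other rotamer pushes C2 against C4. That places the oxirane oxygen on the face that corresponds to the wrong configuration at C1. The C1–O stereocentre is therefore made by reduction. The oxirane closes from the chlorohydrin 19, which comes from the chloromethyl ketone 18; a hydride entering from the same open sector gives the required 1R centre, and a chiral oxazaborolidine enforces it. Ketone 18 is traced through alcohol 17 to aldehyde 16 by cutting C1–C2, with a chloromethyl carbanion as forward partner. The ring is closed while O9 is still silylated, so that O9 cannot compete for C2.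

**C8 and C9 oxygens (16, 15, 14, 13, 12 to 11).** C8–O is cut back to the silyl enol ether 12. The C9 ketone of 11 can enolise only towards C8 because C10 is quaternary, and oxidation from the less hindered upper face puts O8 trans to the C7 arm. The C9 hydroxyl comes from ketone 13 by equatorial hydride delivery and has to end up axial and cis to O8. All four hydroxyls are carried as triethylsilyl ethers (15), of which only the primary one is oxidised to 16.

**C5–C4 and C10–C1 (11 to 6, 7 and 8).** This is the central disconnection. Both exocyclic bonds at the C5–C10 edge are cut at once, giving cis-4-hydroxycarvone (6), isopropenylmagnesium bromide (7) and formaldehyde (8). It is preferred to any ring-forming disconnection because the ring and C7 are already present in 6. The magnesium alkoxide of 6 can deliver 7 to C5 on its own face, and the resulting enolate 10 accepts 8 at C10 from the opposite face. Two bonds, the quaternary centre and two stereocentres are gained in one flask.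

**γ-Oxygen (6, 5, 4, 3 to 1).** The C6–O bond is cut back to carvone through its through-conjugated silyl dienol ether 3. Oxidation of 3 should occur anti to the isopropenyl group and give the trans alcohol 4; the cis relation needed for the key step is then obtained by SN2 inversion through ester 5.

## Alternatives that were turned down

**Alternative 1: ester-tethered intramolecular Diels–Alder reaction.**
- Disconnection: the ring is cut at C5–C10 and C6–C7.
- Key step: the triene ester A1, a (Z)-3-acyloxyacryloyl oxazolidinone imide joined through the C12 ester to a diene, would cyclise under Me2AlCl to the bicyclic lactone A2, a cyclohexene cis-fused to an O6 lactone.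
- For it: one step sets C5, C6, C7 and the quaternary C10, with absolute control from the auxiliary, and leaves C8=C9 for a later cis-dihydroxylation.
- Against it: ester tethers prefer the extended conformation, so such cyclisations are slow. The diene terminus C10 is disubstituted, so one of its groups must sit in the inside position of the transition state. The dienophile is an acyl enol ester that a Lewis acid can cleave. After the cycloaddition the imide carbon is only C4, so C3 and C15 are still missing; the lactone sits on O6 and must be moved to O8 and methylenated.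
- Comparison: A2 is stronger in that its stereochemistry does not depend on the facial bias of a cyclic enolate. The chosen route takes C7 and both arms from the chiral pool, needs no auxiliary, and has a shorter path after its key step.

**Alternative 2: pinacol closure across C8–C9.**
- Disconnection: the ring is cut at C8–C9.
- Key step: SmI2 would reduce the dialdehyde A3 to a samarium-bridged bis-ketyl that couples to the cis-8,9-diol A4.
- For it: the cis-diol arises in one step and its cis relation is inherent to the chelated intermediate. The chosen route spends three steps on this and relies on a delicate hydride selectivity, so A4 is stronger on that point.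
- Against it: A3 is an open chain with four contiguous stereocentres, including the quaternary C10, and has no cheap chiral source. C7 is epimerisable next to its aldehyde. Two cis-diols (both oxygens up or both down) can form, and nothing compelling favours the upper pair. The C10 vinyl group of A4 meets the C1 facial problem described above.
- Comparison: the chosen route offers the ring and C7 from carvone, the C5/C10 edge in one operation, and C1 set by reduction before any acceptor exists.

**Alternative 3: chromium allylation closing carbocycle and lactone.**
- Disconnection: C7–C8 and O8–C12 are cut.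
- Key step: CrCl2 would turn the 2-(bromomethyl)enoate A5 into an allylchromium species whose γ-carbon adds to the C8 aldehyde; the alkoxide then lactonises to give A6.
- For it: A6 is only a handful of steps from the target. The methylene lactone appears at the right oxidation level and the oxygens are already differentiated. On the length of the endgame this alternative is clearly stronger.
- Against it: the cost moves into A5, an acyclic array with C5, C6, C9 and the quaternary C10. The aldehyde is hindered, next to C9 and the quaternary centre. The closure must set C7 and C8 trans to each other and in the right sense relative to C6 and C9, which depends on an unproven ring-forming transition state. The C10 vinyl group must again be epoxidised with the C1 problem unsolved.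
- Comparison: the chosen route reaches its key-step precursor in four steps from carvone and derives every ring stereocentre from one resident centre.

Key step: step 5

Remark on the chemistry: the oxidation in step 2 is assumed to give mainly the 4,5-trans alcohol 4, so the inversion of steps 3 and 4 is part of the route.

## Route

Step 1
Reactants: 1 (S)-(+)-carvone
Product: 3 trimethyl{[(5R)-2-methyl-5-(prop-1-en-2-yl)cyclohexa-1,3-dien-1-yl]oxy}silane, via bromomagnesium dienolate 2 (not isolated)
Conditions: MeMgBr, FeCl3 (5 mol %), Et2O, −20 °C; then Me3SiCl, Et3N, DMPU, −20 °C → rt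
Reagents that add atoms: chlorotrimethylsilane, C[Si](C)(C)Cl
Why: Iron-catalysed γ-deprotonation of the enone by the Grignard reagent gives the through-conjugated dienolate, which is silylated on oxygen (thermodynamic silyl dienol ether formation); C7 is not touched, so the carvone stereocentre is kept (the descriptor changes only because the ring priorities change).

Step 2
Reactants: 3 trimethylsilyl dienol ether
Product: 4 trans-4-hydroxycarvone (4R,5S)-4-hydroxy-2-methyl-5-(prop-1-en-2-yl)cyclohex-2-en-1-one
Conditions: mCPBA, hexane, −15 °C → rt; then aq. citric acid, THF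
Reagents that add atoms: 3-chloroperoxybenzoic acid (mCPBA), OOC(=O)c1cccc(Cl)c1
Why: Vinylogous Rubottom oxidation: the peracid epoxidises the distal C5=C6 bond of the 1-silyloxydiene (largest HOMO coefficient at the γ-terminus, far more electron-rich than the isopropenyl group), the silyloxy group opens the oxirane to the γ-oxygenated enone, and the oxidant should approach C6 anti to the neighbouring isopropenyl group; any cis isomer 6 formed directly can be separated and used in step 5.

Step 3
Reactants: 4 trans-4-hydroxycarvone
Product: 5 (1S,6S)-3-methyl-4-oxo-6-(prop-1-en-2-yl)cyclohex-2-en-1-yl 4-nitrobenzoate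
Conditions: 4-nitrobenzoic acid, PPh3, diisopropyl azodicarboxylate, THF, 0 °C → rt
Reagents that add atoms: 4-nitrobenzoic acid, OC(=O)c1ccc(cc1)[N+](=O)[O-]
Why: Mitsunobu reaction: the allylic alkoxyphosphonium salt is displaced by the carboxylate in an SN2 sense (the SN2' position is the enone α-carbon and is not attacked), which inverts C6 and puts the oxygen cis to the isopropenyl group; the acidic nucleophile is chosen because C6 is flanked by a branched carbon.

Step 4
Reactants: 5 cis 4-nitrobenzoate
Product: 6 cis-4-hydroxycarvone (4S,5S)-4-hydroxy-2-methyl-5-(prop-1-en-2-yl)cyclohex-2-en-1-one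
Conditions: K2CO3 (cat.), MeOH, 0 °C
Reagents that add atoms: none
Why: Base-catalysed transesterification of the electron-poor aryl ester proceeds by acyl–oxygen cleavage at low temperature and so leaves C6 and C7 untouched.

Step 5
Reactants: 6 cis-4-hydroxycarvone; 7 isopropenylmagnesium bromide; 8 formaldehyde
Product: 11 (2R,3S,4R,5S)-4-hydroxy-2-(hydroxymethyl)-2-methyl-3,5-di(prop-1-en-2-yl)cyclohexan-1-one, via bromomagnesium alkoxide 9 (not isolated), via bromomagnesium alkoxide–enolate 10 (not isolated)
Conditions: 7 (3 equiv), THF, −78 → 0 °C; then 8 (monomeric, from cracked paraformaldehyde, excess), −78 → −40 °C; aq. NH4Cl at −40 °C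
Reagents that add atoms: none
Why: The first equivalent of 7 deprotonates the hydroxyl (propene is lost) to give alkoxide 9; a second equivalent binds to this alkoxide and transfers its isopropenyl group through a cyclic chelate to the adjacent β-carbon C5 on the face that carries O6, forming C5–C4 and the enolate 10 across C9 and C10. The closest known reaction type is the alkoxide-directed (ligand-assisted) conjugate addition of Grignard reagents to 4-hydroxycyclohex-2-enones and quinol alkoxides, run without copper and followed by aldol capture of the enolate. The regiodefined, fully substituted enolate then adds to monomeric formaldehyde at C10, forming C10–C1 and the quaternary centre. No ring is closed; only the two exocyclic bonds C5–C4 and C10–C1 are made. C5 is controlled by intramolecular delivery from the C6 alkoxide, which has to override the usual preference of 5-substituted cyclohexenones for attack anti to the C7 substituent and gives the all-cis C5/C6/C7 array. C10 is controlled by the new C5 substituent: formaldehyde approaches the enolate anti to the adjacent isopropenyl group, which is also the face free of the alkoxide and of the C7 group, so C1 ends up trans to the C5 arm. The step needs 1,4- and not 1,2-addition of an alkenyl Grignard reagent and cis delivery; both rest on the magnesium chelate, which is why the hydroxyl is left free and copper and strongly coordinating cosolvents are avoided. The aldol is run and quenched cold so that the β-hydroxy ketone does not lose formaldehyde by retro-aldol reaction.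

Step 6
Reactants: 11 keto diol
Product: 12 tris(triethylsilyl) derivative of 11 (1-O and 6-O silyl ethers, 9-silyloxy C8=C9 enol ether)
Conditions: Et3SiOTf (3.6 equiv), Et3N, CH2Cl2, −78 → 0 °C
Reagents that add atoms: triethylsilyl trifluoromethanesulfonate, CC[Si](CC)(CC)OS(=O)(=O)C(F)(F)F
Why: The silyl triflate with amine base silylates the primary and the hindered axial secondary hydroxyl and converts the ketone into its silyl enol ether in one operation; C10 is quaternary, so enolisation can only go towards C8, and silylation of O1 closes the retro-aldol pathway.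

Step 7
Reactants: 12 tris(triethylsilyl) enol ether
Product: 13 C9 ketone with 1-O, 6-O and 8-O triethylsilyl groups (O8 on the upper face)
Conditions: mCPBA (1.05 equiv), hexane/CH2Cl2, −15 °C → rt
Reagents that add atoms: 3-chloroperoxybenzoic acid (mCPBA), OOC(=O)c1cccc(Cl)c1
Why: Rubottom oxidation: the silyl enol ether is epoxidised in preference to the two 1,1-disubstituted alkenes and the silyloxy oxirane rearranges by 1,4-silyl shift to the α-silyloxy ketone; the lower face of C8=C9 is screened by the pseudo-axial C14 methyl and the axial C6 silyloxy group, so oxygen enters from the upper face, trans to the C7 isopropenyl group. Partial loss of the O8 silyl group would not matter, because steps 8 and 9 converge on 15.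

Step 8
Reactants: 13 α-silyloxy ketone
Product: 14 C9 alcohol (O9 on the upper face, cis to O8) with 1-O, 6-O and 8-O triethylsilyl groups
Conditions: LiBH(s-Bu)3 (L-Selectride), THF, −78 °C; then H2O
Reagents that add atoms: none
Why: A bulky trialkylborohydride attacks cyclohexanones along the equatorial trajectory and avoids the axial path past the axial hydrogens on C5 and C7, which gives the axial C9 alcohol cis to the equatorial O8; the same outcome is known for 2-oxygenated 3-oxo-4,4-dimethyl triterpenoids, which also carry an axial methyl next to the carbonyl. Silyl migration between O8 and O9 would be of no consequence, since both are silylated in step 9.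

Step 9
Reactants: 14 C9 alcohol
Product: 15 1,6,8,9-tetrakis(triethylsilyl) ether
Conditions: Et3SiOTf, 2,6-lutidine, CH2Cl2, 0 °C
Reagents that add atoms: triethylsilyl trifluoromethanesulfonate, CC[Si](CC)(CC)OS(=O)(=O)C(F)(F)F
Why: Silylation of a hindered secondary alcohol with a silyl triflate and a hindered pyridine base; the three secondary oxygens are now inert to the two oxidations that follow.

Step 10
Reactants: 15 tetrakis(triethylsilyl) ether
Product: 16 C1 aldehyde, 6,8,9-tris(triethylsilyl) ether
Conditions: (COCl)2, DMSO, CH2Cl2, −78 → −35 °C; then Et3N, −78 → 0 °C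
Reagents that add atoms: none
Why: Swern oxidation applied directly to a silyl ether: the activated sulfonium species cleaves the primary triethylsilyl ether much faster than the hindered secondary ones and the alkoxysulfonium salt collapses to the aldehyde on addition of base; C10 is quaternary, so the aldehyde cannot epimerise.

Step 11
Reactants: 16 aldehyde
Product: 17 2-chloro-1-hydroxyethyl compound (both C1 epimers), 6,8,9-tris(triethylsilyl) ether
Conditions: ClCH2I, MeLi·LiBr, THF/Et2O, −78 °C; AcOH, −78 °C
Reagents that add atoms: chloroiodomethane, ClCI
Why: Chloromethyllithium, made by iodine–lithium exchange in the presence of the aldehyde, adds to the non-enolisable aldehyde and forms C1–C2; the cold quench keeps the lithium alkoxide from closing to an oxirane, and the C1 configuration does not matter because step 12 erases it.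

Step 12
Reactants: 17 chlorohydrin mixture
Product: 18 chloromethyl ketone (C1 carbonyl), 6,8,9-tris(triethylsilyl) ether
Conditions: Dess–Martin periodinane, pyridine, CH2Cl2, 0 °C → rt
Reagents that add atoms: none
Why: Dess–Martin oxidation of a hindered secondary alcohol to the α-chloro ketone under buffered conditions; silyl ethers, alkenes and the primary chloride are inert, and the ketone has no enolisable hydrogen on the C10 side.

Step 13
Reactants: 18 chloromethyl ketone
Product: 20 (1R)-oxirane 6,8,9-tris(triethylsilyl) ether, via (1R)-chlorohydrin 19 (not isolated)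
Conditions: (R)-1-methyl-3,3-diphenyltetrahydro-1H,3H-pyrrolo[1,2-c][1,3,2]oxazaborole (0.5 equiv), catecholborane, toluene, −78 → −40 °C; then K2CO3, MeOH, 0 °C → rt
Reagents that add atoms: none
Why: Corey–Bakshi–Shibata reduction: the oxazaborolidine binds the ketone anti to the fully substituted C10 and, with the R catalyst and a large tert-alkyl against a small chloromethyl group, delivers hydride to the face that gives the 1R chlorohydrin. The substrate's own preference is matched, since the hydride then enters from the open sector between C9 and C14, anti to C5. The alkoxide closes the oxirane by 3-exo-tet displacement at the primary C2, with retention at C1.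

Step 14
Reactants: 20 oxirane tris(triethylsilyl) ether
Product: 21 (1R)-oxirane 6,8,9-triol
Conditions: Bu4NF, THF, 0 °C → rt
Reagents that add atoms: none
Why: Fluoride cleaves the three triethylsilyl ethers under non-acidic conditions; the oxirane is stable to fluoride, and the only base-mediated opening available to O9 would be a disfavoured 5-endo attack at C2.

Step 15
Reactants: 21 oxirane triol
Product: 22 8,9-cyclic carbonate with free 6-hydroxyl
Conditions: 1,1'-carbonyldiimidazole (1.2 equiv), CH2Cl2, rt
Reagents that add atoms: 1,1'-carbonyldiimidazole, O=C(n1ccnc1)n1ccnc1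
Why: The cis-8,9-diol closes to its five-membered cyclic carbonate; the axial O6 hydroxyl, flanked by two branched carbons and 1,3-diaxial to C14, reacts far more slowly and has no cis neighbour to cyclise with.

Step 16
Reactants: 22 cyclic carbonate
Product: 23 6-methacrylate 8,9-cyclic carbonate
Conditions: methacrylic anhydride, 4-(dimethylamino)pyridine, Et3N, 2,6-di-tert-butyl-4-methylphenol (trace), toluene, 60 °C
Reagents that add atoms: methacrylic anhydride, CC(=C)C(=O)OC(=O)C(C)=C
Why: Nucleophile-catalysed acylation of a hindered secondary alcohol with an anhydride, placed here because no enal or lactone is yet present and forcing conditions can be used; the phenol suppresses radical polymerisation.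

Step 17
Reactants: 23 methacrylate carbonate
Product: 24 6-methacrylate 8,9-diol
Conditions: K2CO3 (cat.), MeOH, 0 °C
Reagents that add atoms: none
Why: A strained five-membered cyclic carbonate undergoes methanolysis much faster than a hindered, conjugated secondary ester, so catalytic carbonate in methanol at 0 °C should free the diol and leave the methacrylate (transesterification).

Step 18
Reactants: 24 methacrylate diol
Product: 25 6-methacrylate 3,8,9,12-tetraol (both arms 3-hydroxyprop-1-en-2-yl)
Conditions: SeO2 (0.5 equiv), t-BuOOH, CH2Cl2, rt
Reagents that add atoms: selenium dioxide, O=[Se]=O (transfers the oxygen); tert-butyl hydroperoxide, CC(C)(C)OO (terminal oxidant)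
Why: Selenium-catalysed allylic oxidation (ene reaction at the terminal methylene, then 2,3-sigmatropic shift) converts both isopropenyl methyl groups into hydroxymethyl groups; the electron-poor methacrylate is a poor ene partner, and partial over-oxidation to the aldehydes is harmless because step 19 brings all material to the same oxidation level.

Step 19
Reactants: 25 tetraol
Product: 28 CNP0228781.2 (target), via dialdehyde 26 (not isolated), via lactol 27 (not isolated)
Conditions: MnO2 (activated, excess), CH2Cl2, rt
Reagents that add atoms: none
Why: MnO2 oxidises only allylic alcohols: C3 gives the enal, C12 gives an aldehyde that the neighbouring equatorial O8 hydroxyl captures as the trans-fused lactol, and this allylic hemiacetal is oxidised on to the α-methylene lactone (oxidative lactonisation of a 2-methylene-1,4-diol). The axial O9 hydroxyl cannot reach C3 or C12, O6 is acylated, cleavage of the hindered 8,9-diol should be much slower than allylic oxidation, and no stereocentre is touched.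

## Compound list

1 | (S)-(+)-carvone, (5S)-2-methyl-5-(prop-1-en-2-yl)cyclohex-2-en-1-one | CC1=CC[C@@H](CC1=O)C(C)=C | starting material
2 | bromomagnesium dienolate of 1 (O–C9=C10–C5=C6) | CC1=C(O[Mg]Br)C[C@@H](C(C)=C)C=C1 | intermediate (not isolated)
3 | trimethyl{[(5R)-2-methyl-5-(prop-1-en-2-yl)cyclohexa-1,3-dien-1-yl]oxy}silane | CC1=C(O[Si](C)(C)C)C[C@@H](C(C)=C)C=C1 | intermediate
4 | trans-4-hydroxycarvone, (4R,5S)-4-hydroxy-2-methyl-5-(prop-1-en-2-yl)cyclohex-2-en-1-one | CC1=C[C@@H](O)[C@H](C(C)=C)CC1=O | intermediate
5 | (1S,6S)-3-methyl-4-oxo-6-(prop-1-en-2-yl)cyclohex-2-en-1-yl 4-nitrobenzoate | CC1=C[C@H](OC(=O)c2ccc(cc2)[N+](=O)[O-])[C@H](C(C)=C)CC1=O | intermediate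
6 | cis-4-hydroxycarvone, (4S,5S)-4-hydroxy-2-methyl-5-(prop-1-en-2-yl)cyclohex-2-en-1-one | CC1=C[C@H](O)[C@H](C(C)=C)CC1=O | intermediate
7 | isopropenylmagnesium bromide | C=C(C)[Mg]Br | starting material
8 | formaldehyde | C=O | starting material
9 | bromomagnesium alkoxide of 6 | CC1=C[C@H](O[Mg]Br)[C@H](C(C)=C)CC1=O | intermediate (not isolated)
10 | bis(bromomagnesium) 6-alkoxide C9=C10 enolate with the new C5 isopropenyl group | Br[Mg]O[C@@H]1[C@H](C(C)=C)CC(O[Mg]Br)=C(C)[C@@H]1C(C)=C | intermediate (not isolated)
11 | (2R,3S,4R,5S)-4-hydroxy-2-(hydroxymethyl)-2-methyl-3,5-di(prop-1-en-2-yl)cyclohexan-1-one (C9 ketone; both isopropenyl groups and O6 on the lower face, C1 on the upper face) | O[C@@H]1[C@H](C(C)=C)CC(=O)[C@@](C)(CO)[C@@H]1C(C)=C | intermediate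
12 | tris(triethylsilyl) derivative of 11: 1-O and 6-O silyl ethers, 9-silyloxy C8=C9 enol ether | CC[Si](CC)(CC)O[C@@H]1[C@H](C(C)=C)C=C(O[Si](CC)(CC)CC)[C@@](C)(CO[Si](CC)(CC)CC)[C@@H]1C(C)=C | intermediate
13 | C9 ketone with 1-O, 6-O and 8-O triethylsilyl groups, O8 on the upper face | CC[Si](CC)(CC)O[C@@H]1[C@H](C(C)=C)[C@@H](O[Si](CC)(CC)CC)C(=O)[C@@](C)(CO[Si](CC)(CC)CC)[C@@H]1C(C)=C | intermediate
14 | C9 alcohol (O9 upper face, cis to O8) with 1-O, 6-O and 8-O triethylsilyl groups | CC[Si](CC)(CC)O[C@@H]1[C@H](C(C)=C)[C@@H](O[Si](CC)(CC)CC)[C@@H](O)[C@@](C)(CO[Si](CC)(CC)CC)[C@@H]1C(C)=C | intermediate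
15 | 1,6,8,9-tetrakis(triethylsilyl) ether | CC[Si](CC)(CC)O[C@@H]1[C@H](C(C)=C)[C@@H](O[Si](CC)(CC)CC)[C@@H](O[Si](CC)(CC)CC)[C@@](C)(CO[Si](CC)(CC)CC)[C@@H]1C(C)=C | intermediate
16 | C1 aldehyde, 6,8,9-tris(triethylsilyl) ether | CC[Si](CC)(CC)O[C@@H]1[C@H](C(C)=C)[C@@H](O[Si](CC)(CC)CC)[C@@H](O[Si](CC)(CC)CC)[C@@](C)(C=O)[C@@H]1C(C)=C | intermediate
17 | 2-chloro-1-hydroxyethyl compound (both C1 epimers), 6,8,9-tris(triethylsilyl) ether | CC[Si](CC)(CC)O[C@@H]1[C@H](C(C)=C)[C@@H](O[Si](CC)(CC)CC)[C@@H](O[Si](CC)(CC)CC)[C@@](C)(C(O)CCl)[C@@H]1C(C)=C | intermediate
18 | chloromethyl ketone (C1 carbonyl), 6,8,9-tris(triethylsilyl) ether | CC[Si](CC)(CC)O[C@@H]1[C@H](C(C)=C)[C@@H](O[Si](CC)(CC)CC)[C@@H](O[Si](CC)(CC)CC)[C@@](C)(C(=O)CCl)[C@@H]1C(C)=C | intermediate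
19 | (1R)-chlorohydrin, 6,8,9-tris(triethylsilyl) ether | CC[Si](CC)(CC)O[C@@H]1[C@H](C(C)=C)[C@@H](O[Si](CC)(CC)CC)[C@@H](O[Si](CC)(CC)CC)[C@@](C)([C@@H](O)CCl)[C@@H]1C(C)=C | intermediate (not isolated)
20 | (1R)-oxirane, 6,8,9-tris(triethylsilyl) ether | CC[Si](CC)(CC)O[C@@H]1[C@H](C(C)=C)[C@@H](O[Si](CC)(CC)CC)[C@@H](O[Si](CC)(CC)CC)[C@@](C)([C@@H]2CO2)[C@@H]1C(C)=C | intermediate
21 | (1R)-oxirane 6,8,9-triol | O[C@@H]1[C@H](C(C)=C)[C@@H](O)[C@@H](O)[C@@](C)([C@@H]2CO2)[C@@H]1C(C)=C | intermediate
22 | 8,9-cyclic carbonate of 21 (6-hydroxyl free) | O[C@@H]1[C@H](C(C)=C)[C@H]2OC(=O)O[C@H]2[C@@](C)([C@@H]3CO3)[C@@H]1C(C)=C | intermediate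
23 | 6-methacrylate 8,9-cyclic carbonate | C=C(C)C(=O)O[C@@H]1[C@H](C(C)=C)[C@H]2OC(=O)O[C@H]2[C@@](C)([C@@H]3CO3)[C@@H]1C(C)=C | intermediate
24 | 6-methacrylate 8,9-diol | C=C(C)C(=O)O[C@@H]1[C@H](C(C)=C)[C@@H](O)[C@@H](O)[C@@](C)([C@@H]2CO2)[C@@H]1C(C)=C | intermediate
25 | 6-methacrylate 3,8,9,12-tetraol | C=C(C)C(=O)O[C@@H]1[C@H](C(=C)CO)[C@@H](O)[C@@H](O)[C@@](C)([C@@H]2CO2)[C@@H]1C(=C)CO | intermediate
26 | 3,12-dialdehyde 8,9-diol | C=C(C)C(=O)O[C@@H]1[C@H](C(=C)C=O)[C@@H](O)[C@@H](O)[C@@](C)([C@@H]2CO2)[C@@H]1C(=C)C=O | intermediate (not isolated)
27 | 12,8-lactol (both anomers) with C3 aldehyde | C=C(C)C(=O)O[C@@H]1[C@@H]2C(=C)C(O)O[C@H]2[C@@H](O)[C@@](C)([C@@H]2CO2)[C@@H]1C(=C)C=O | intermediate (not isolated)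
28 | CNP0228781.2 | C=C(C)C(=O)O[C@@H]1[C@@H]2C(=C)C(=O)O[C@H]2[C@@H](O)[C@@](C)([C@@H]2CO2)[C@@H]1C(=C)C=O | target

## Step count and least certain steps

Total step count: 19. Longest linear sequence: 19 steps, from 1 to 28; 7 and 8 are used as purchased.

**Step 5 (key step).** The alkenyl Grignard reagent may add directly to the C9 carbonyl or arrive anti to the alkoxide, because the directed path brings the incoming group into a 1,3-syn relation with the C7 isopropenyl group. The hindered enolate may also be lost by proton transfer or retro-aldol reaction before formaldehyde captures it. Fallback, from 6 and back at 11: the two bonds are made in separate operations and the transferring metal is changed. Compound 6 is converted into its chloromagnesium alkoxide with t-BuMgCl. The isopropenyl group is then delivered from dimethyl(isopropenyl)alane (from 7 and Me2AlCl), a directed conjugate transfer from aluminium that is known for 4-hydroxy enones and has little tendency to attack ketones. The enolate is silylated with Me3SiCl and Et3N to the bis(trimethylsilyl) enol ether F1. F1 is hydroxymethylated at C10 with aqueous formaldehyde and Yb(OTf)3 in THF (Mukaiyama aldol), again anti to the C5 arm, and the O6 silyl group is lost on acidic work-up to give 11.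

**Step 2.** The peracid may attack the more substituted silyl enol ether bond C9=C10, which would oxidise C10 and not C6, or its acid may strip the silyl group and return 1. Fallback, from 3 and back at 4: oxygen is introduced by cycloaddition, which fixes the regiochemistry. Sensitised photo-oxygenation (O2, 5,10,15,20-tetraphenylporphyrin, visible light, CH2Cl2, −78 °C) adds singlet oxygen across C9 and C6 anti to the isopropenyl group to give the silyloxy endoperoxide F2. F2 collapses in methanol to the trans γ-hydroperoxy enone F3, and PPh3 reduces F3 to 4.

**Step 8.** Hydride may arrive along the axial path from the upper face and give the equatorial C9 epimer, because the equatorial path passes the axial C14 methyl group. Fallback, from 11 and back at 15: the cis-diol is made by directed syn-dihydroxylation in place of oxidation and reduction. Compound 11 is silylated without enolisation (Et3SiOTf, 2,6-lutidine, −78 °C) to the bis(triethylsilyl) ketone F4. KN(SiMe3)2 and PhNTf2 give the C8=C9 enol triflate F5, which is reduced with Pd(OAc)2, PPh3, HCO2H and Et3N to the cyclohexene F6. The primary silyl ether is removed (pyridinium 4-toluenesulfonate, MeOH, 0 °C) to give the homoallylic alcohol F7. OsO4 with N,N,N',N'-tetramethylethylenediamine at −78 °C, guided by hydrogen bonding to the C1 hydroxyl on the upper face and reinforced by approach anti to the C7 arm, gives the triol F8. Silylation of its three free hydroxyls with Et3SiOTf gives 15.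

**Step 13.** Catalyst turnover at the hindered ketone may be slow enough for uncatalysed, unselective reduction to compete, which would erode the C1 configuration. Fallback, from 18 and back at 20: the reduction and ring closure are run as before, and the unwanted 1S oxirane F9 is separated and inverted. CsOAc in DMF opens F9 at the primary C2 to the hydroxy acetate F10. Mesylation (MeSO2Cl, Et3N) gives the mesylate F11. K2CO3 in MeOH cleaves the acetate, and the C2 alkoxide displaces the mesylate with inversion at C1 to give 20.

**Step 17.** Methoxide may also attack the methacrylate, by transesterification or conjugate addition, while the carbonate is cleaved. Fallback, from 21 and back at 24: the diol is masked with groups that come off with fluoride. Et3SiCl and imidazole silylate the more accessible O8 and O9 to the 8,9-bis(triethylsilyl) ether F12. Acylation as in step 16 gives the methacrylate F13, and Bu4NF buffered with AcOH releases 24.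

**Step 18.** The ene reaction may abstract the ring methine hydrogens on C5 and C7 in place of the methyl hydrogens, or stop after one arm. Fallback, from 24 and back at 26, which step 19 carries on to 28: the methyl groups are functionalised by ene-type chlorination. Ca(OCl)2 with CO2 in CH2Cl2/H2O should give the bis(allylic chloride) F14, with the double bonds moved to the former methyl carbons. N-Methylmorpholine N-oxide in MeCN oxidises F14 to the dialdehyde 26.

## Further compounds

F1 | step 5 | bis(trimethylsilyl) derivative: 6-O-trimethylsilyl ether, 9-trimethylsilyloxy C9=C10 enol ether, C5 isopropenyl on the lower face | C[Si](C)(C)O[C@@H]1[C@H](C(C)=C)CC(O[Si](C)(C)C)=C(C)[C@@H]1C(C)=C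
F2 | step 2 | silyloxy endoperoxide (dioxygen bridge from C9 to C6, anti to the isopropenyl group) | CC1=C[C@H]2OO[C@]1(O[Si](C)(C)C)C[C@H]2C(C)=C
F3 | step 2 | trans-4-hydroperoxycarvone | CC1=C[C@@H](OO)[C@H](C(C)=C)CC1=O
F4 | step 8 | 1,6-bis(triethylsilyl) ether of 11 | CC[Si](CC)(CC)O[C@@H]1[C@H](C(C)=C)CC(=O)[C@@](C)(CO[Si](CC)(CC)CC)[C@@H]1C(C)=C
F5 | step 8 | C8=C9 enol triflate, 1,6-bis(triethylsilyl) ether | CC[Si](CC)(CC)O[C@@H]1[C@H](C(C)=C)C=C(OS(=O)(=O)C(F)(F)F)[C@@](C)(CO[Si](CC)(CC)CC)[C@@H]1C(C)=C
F6 | step 8 | C8=C9 cyclohexene, 1,6-bis(triethylsilyl) ether | CC[Si](CC)(CC)O[C@@H]1[C@H](C(C)=C)C=C[C@@](C)(CO[Si](CC)(CC)CC)[C@@H]1C(C)=C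
F7 | step 8 | C8=C9 cyclohexene with free C1 hydroxyl, 6-O-triethylsilyl ether | CC[Si](CC)(CC)O[C@@H]1[C@H](C(C)=C)C=C[C@@](C)(CO)[C@@H]1C(C)=C
F8 | step 8 | 1,8,9-triol (O8 and O9 on the upper face), 6-O-triethylsilyl ether | CC[Si](CC)(CC)O[C@@H]1[C@H](C(C)=C)[C@@H](O)[C@@H](O)[C@@](C)(CO)[C@@H]1C(C)=C
F9 | step 13 | (1S)-oxirane, 6,8,9-tris(triethylsilyl) ether (C1 epimer of 20) | CC[Si](CC)(CC)O[C@@H]1[C@H](C(C)=C)[C@@H](O[Si](CC)(CC)CC)[C@@H](O[Si](CC)(CC)CC)[C@@](C)([C@H]2CO2)[C@@H]1C(C)=C
F10 | step 13 | (1S)-1-hydroxy-2-acetoxyethyl compound, 6,8,9-tris(triethylsilyl) ether | CC[Si](CC)(CC)O[C@@H]1[C@H](C(C)=C)[C@@H](O[Si](CC)(CC)CC)[C@@H](O[Si](CC)(CC)CC)[C@@](C)([C@H](O)COC(C)=O)[C@@H]1C(C)=C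
F11 | step 13 | (1S)-1-mesyloxy-2-acetoxyethyl compound, 6,8,9-tris(triethylsilyl) ether | CC[Si](CC)(CC)O[C@@H]1[C@H](C(C)=C)[C@@H](O[Si](CC)(CC)CC)[C@@H](O[Si](CC)(CC)CC)[C@@](C)([C@H](OS(C)(=O)=O)COC(C)=O)[C@@H]1C(C)=C
F12 | step 17 | (1R)-oxirane 8,9-bis(triethylsilyl) ether with free 6-hydroxyl | O[C@@H]1[C@H](C(C)=C)[C@@H](O[Si](CC)(CC)CC)[C@@H](O[Si](CC)(CC)CC)[C@@](C)([C@@H]2CO2)[C@@H]1C(C)=C
F13 | step 17 | 6-methacrylate 8,9-bis(triethylsilyl) ether | C=C(C)C(=O)O[C@@H]1[C@H](C(C)=C)[C@@H](O[Si](CC)(CC)CC)[C@@H](O[Si](CC)(CC)CC)[C@@](C)([C@@H]2CO2)[C@@H]1C(C)=C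
F14 | step 18 | 6-methacrylate 8,9-diol with both arms as 3-chloroprop-1-en-2-yl | C=C(C)C(=O)O[C@@H]1[C@H](C(=C)CCl)[C@@H](O)[C@@H](O)[C@@](C)([C@@H]2CO2)[C@@H]1C(=C)CCl
A1 | alternative 1 | (Z)-3-[(4S)-4-benzyl-2-oxooxazolidin-3-yl]-3-oxoprop-1-en-1-yl (3E,5Z)-7-[(tert-butyldimethylsilyl)oxy]-6-methylhepta-3,5-dienoate | C/C(CO[Si](C)(C)C(C)(C)C)=C/C=C/CC(=O)O/C=C\C(=O)N1C(=O)OC[C@@H]1Cc1ccccc1
A2 | alternative 1 | cis-fused O6–C12 lactone cyclohexene with C5 imide and C10 quaternary centre | O=C1C[C@@H]2C=C[C@@](C)(CO[Si](C)(C)C(C)(C)C)[C@H](C(=O)N3C(=O)OC[C@@H]3Cc4ccccc4)[C@@H]2O1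
A3 | alternative 2 | 3-[(tert-butyldimethylsilyl)oxy]-5-ethenyl-5-methyl-2,4-di(prop-1-en-2-yl)hexanedial | O=C[C@@H](C(C)=C)[C@@H](O[Si](C)(C)C(C)(C)C)[C@@H](C(C)=C)[C@](C)(C=C)C=O
A4 | alternative 2 | cis-8,9-diol of the bis(isopropenyl) vinyl cyclohexane, C6 silyl ether | CC(C)(C)[Si](C)(C)O[C@@H]1[C@H](C(C)=C)[C@@H](O)[C@@H](O)[C@@](C)(C=C)[C@@H]1C(C)=C
A5 | alternative 3 | methyl (Z)-2-(bromomethyl)enoate carrying the C8 aldehyde, O6 triethylsilyl, O9 and O3 tert-butyldimethylsilyl ethers | O=C[C@@H](O[Si](C)(C)C(C)(C)C)[C@@](C)(C=C)[C@H](C(=C)CO[Si](C)(C)C(C)(C)C)[C@H](O[Si](CC)(CC)CC)/C=C(\CBr)C(=O)OC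
A6 | alternative 3 | trans-fused α-methylene lactone on the fully substituted cyclohexane, tris-silyl ether | CC[Si](CC)(CC)O[C@@H]1[C@@H]2C(=C)C(=O)O[C@H]2[C@@H](O[Si](C)(C)C(C)(C)C)[C@@](C)(C=C)[C@@H]1C(=C)CO[Si](C)(C)C(C)(C)C
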